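Retrosynthetic cuts, in order: the two 2-methylbutanoate C–O bonds (O1, O12) and C18–Cl (back to a 4α,18-epoxide); C12–C13 (the bought butenolide added to a C12 aldehyde); C5–C10 and C8–C9 together (intramolecular Diels–Alder); C4–C5 (boron aldol of two acyclic fragments).
Enabling feature: the trans-decalin (ring A = C1–C5/C10, ring B = C5–C10) has its fusion bond C5–C10 flanked by the quaternary carbons C5 (bearing C19) and C9 (bearing C20), syn-diaxial, and carries oxygen on C1, C4 and C6, the sites for an allylic directing group, a silicon anchor and the oxygen of a 2-silyloxydiene.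
Forward order: an aldehyde fragment (C11, C9, C20, C10, C1–C4) and an enone fragment (C19, C5–C8, C17) are joined by the aldol; a temporary 4H-1,3,2-dioxasiline ring (O4–Si–O6) is closed first; rings A and B then form together; the C4 spiro-epoxide follows; the butenolide ring arrives ready-made at C12; the epoxide is opened by chloride and the two esters go on last.
Stereochemistry: C1 from (R)-5-(hydroxymethyl)butyrolactone; the temporary C4 carbinol from the Ipc-boron aldol; C5, C9 and C10 from the cycloaddition (C8 forms with the wrong sense, is erased as the 8(17)-alkene and is reset by enone reduction, C6 by hydride); C4 from the 19-OH-directed epoxidation; C12 from a ligand-controlled chromium addition; the acyl α-carbons from (S)-2-methylbutanoic acid.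

Key step: step 12

Remark: clerodane numbering is used for all intermediates (ring A C1–C5 and C10; ring B C5–C10; C11 and methyl C20 on C9; C17 on C8; C18 on C4; C19 on C5); α is the face of C19 and C20, β the face of H-10.
Remark: enolates, organoboranes and organometallic species that live only within one operation are treated as reagent-bound forms of the numbered compounds and carry no number; in the two reagent-controlled additions (steps 8 and 25) the antipode of the boron reagent and of the chromium ligand is defined by the aldehyde face that has to be attacked, the Re face in both.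

Step 1
Reactants: 1 (R)-5-(hydroxymethyl)dihydrofuran-2(3H)-one; 2 ethyl 2-(triphenylphosphoranylidene)propanoate
Product: 4 ethyl (E)-2-methyl-3-[(2R)-5-oxotetrahydrofuran-2-yl]prop-2-enoate, via lactone aldehyde 3 (not isolated)
Conditions: IBX (1.5 equiv), 2 (1.3 equiv), DMSO, rt
Reagents that add atoms: none
Why: Tandem IBX oxidation/Wittig olefination, in which the labile α-acyloxy aldehyde is trapped as it forms by the stabilised α-methyl ylide, should give the E-trisubstituted enoate without touching the stereocentre.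

Step 2
Reactants: 4 ethyl (E)-2-methyl-3-[(2R)-5-oxotetrahydrofuran-2-yl]prop-2-enoate
Product: 5 ethyl (2E,4R)-4-hydroxy-7-[methoxy(methyl)amino]-2-methyl-7-oxohept-2-enoate
Conditions: MeNH(OMe)·HCl (3 equiv), AlMe3 (3 equiv), CH2Cl2, 0 °C → rt
Reagents that add atoms: N,O-dimethylhydroxylamine hydrochloride, CNOC.Cl
Why: Aluminium-amide aminolysis (Weinreb amide formation) should open the γ-lactone much faster than it attacks the conjugated, α-branched ethyl ester, and the C–O stereocentre is not involved.

Step 3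
Reactants: 5 ethyl (2E,4R)-4-hydroxy-7-[methoxy(methyl)amino]-2-methyl-7-oxohept-2-enoate
Product: 6 ethyl (2E,4R)-4-[(tert-butyldimethylsilyl)oxy]-7-[methoxy(methyl)amino]-2-methyl-7-oxohept-2-enoate
Conditions: TBSCl (1.3 equiv), imidazole, DMF, rt
Reagents that add atoms: tert-butyldimethylsilyl chloride, CC(C)(C)[Si](C)(C)Cl
Why: Standard silylation of the secondary allylic alcohol blocks relactonisation and installs the bulky C1 group that later steers the cycloaddition.

Step 4
Reactants: 6 ethyl (2E,4R)-4-[(tert-butyldimethylsilyl)oxy]-7-[methoxy(methyl)amino]-2-methyl-7-oxohept-2-enoate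
Product: 7 ethyl (2E,4R)-4-[(tert-butyldimethylsilyl)oxy]-2-methyl-7-oxohept-2-enoate
Conditions: Cp2Zr(H)Cl (1.5 equiv), THF, rt
Reagents that add atoms: none
Why: Reduction of a tertiary (Weinreb) amide to the aldehyde by the zirconium hydride is known to spare esters and silyl ethers, which a hydride of aluminium would not.

Step 5
Reactants: 8 3-(benzyloxy)propanal
Product: 9 (±)-5-(benzyloxy)pent-1-en-3-ol
Conditions: CH2=CHMgBr (1.2 equiv), THF, −78 → 0 °C
Reagents that add atoms: vinylmagnesium bromide, C=C[Mg]Br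
Why: Grignard 1,2-addition to the aldehyde; the new carbinol centre is oxidised away in the next step.

Step 6
Reactants: 9 (±)-5-(benzyloxy)pent-1-en-3-ol
Product: 10 5-(benzyloxy)pent-1-en-3-one
Conditions: Dess–Martin periodinane, NaHCO3, CH2Cl2, 0 °C (used at once)
Reagents that add atoms: none
Why: Buffered Dess–Martin oxidation gives the vinyl ketone under non-basic conditions, so the β-benzyloxy group is not eliminated and the enone is not left to polymerise.

Step 7
Reactants: 10 5-(benzyloxy)pent-1-en-3-one; 11 allyl phenyl sulfide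
Product: 12 (E)-1-(benzyloxy)-6-(phenylthio)hex-4-en-3-one
Conditions: second-generation Hoveyda–Grubbs catalyst (5 mol %), 11 (3 equiv), CH2Cl2, 40 °C
Reagents that add atoms: none
Why: Olefin cross-metathesis between an electron-poor vinyl ketone and an allyl sulfide, a fast-reacting partner for ruthenium carbenes, should give the E-enone selectively.

Step 8
Reactants: 7 ethyl (2E,4R)-4-[(tert-butyldimethylsilyl)oxy]-2-methyl-7-oxohept-2-enoate; 12 (E)-1-(benzyloxy)-6-(phenylthio)hex-4-en-3-one
Product: 13 ethyl (2E,4R,7S,8R,10E)-8-[(benzyloxy)methyl]-4-[(tert-butyldimethylsilyl)oxy]-7-hydroxy-2-methyl-9-oxo-12-(phenylthio)dodeca-2,10-dienoate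
Conditions: Ipc2BOTf (antipode for Re-face attack, 1.3 equiv), i-Pr2NEt, CH2Cl2, −78 °C; then 7, −78 → −20 °C; MeOH/pH 7 buffer work-up without peroxide
Reagents that add atoms: none
Why: Boron aldol reaction through the Z-enol borinate and a chair transition state gives the syn aldol, the Ipc ligands choosing the Re face of the aldehyde and so setting the carbinol C4 (7S; the remote C1 centre has no influence), while the non-oxidative work-up spares the sulfide and the C5 centre is erased in step 9.

Step 9
Reactants: 13 ethyl (2E,4R,7S,8R,10E)-8-[(benzyloxy)methyl]-4-[(tert-butyldimethylsilyl)oxy]-7-hydroxy-2-methyl-9-oxo-12-(phenylthio)dodeca-2,10-dienoate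
Product: 15 ethyl (2E,4R)-6-{(4S)-5-[(benzyloxy)methyl]-2,2-di-tert-butyl-6-[(E)-3-(phenylthio)prop-1-en-1-yl]-4H-1,3,2-dioxasilin-4-yl}-4-[(tert-butyldimethylsilyl)oxy]-2-methylhex-2-enoate, via silyl triflate ether 14 (not isolated)
Conditions: t-Bu2Si(OTf)2 (1.2 equiv), 2,6-lutidine (3 equiv), CH2Cl2, −78 → 0 °C; then Et3N (3 equiv), 0 °C → rt
Reagents that add atoms: di-tert-butylsilyl bis(trifluoromethanesulfonate), CC(C)(C)[Si](OS(=O)(=O)C(F)(F)F)(OS(=O)(=O)C(F)(F)F)C(C)(C)C
Why: Silylation of the alcohol followed by intramolecular silyl triflate–amine enol silylation of the ketone closes the six-membered silylene ring, in which C4 is necessarily cis to the enol oxygen, so the C5=C6 geometry is fixed and both C5 epimers converge.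

Step 10
Reactants: 15 the dioxasiline ethyl ester of step 9
Product: 16 (2E,4R)-6-{(4S)-5-[(benzyloxy)methyl]-2,2-di-tert-butyl-6-[(E)-3-(phenylthio)prop-1-en-1-yl]-4H-1,3,2-dioxasilin-4-yl}-4-[(tert-butyldimethylsilyl)oxy]-2-methylhex-2-en-1-ol
Conditions: i-Bu2AlH (2.5 equiv), CH2Cl2, −78 °C; aq. potassium sodium tartrate
Reagents that add atoms: none
Why: Aluminium hydride reduction of the enoate to the allylic alcohol leaves the silyl enol ether, silyl ether, sulfide and benzyl ether untouched.

Step 11
Reactants: 16 the allylic alcohol of step 10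
Product: 17 (2E,4R)-6-{(4S)-5-[(benzyloxy)methyl]-2,2-di-tert-butyl-6-[(E)-3-(phenylthio)prop-1-en-1-yl]-4H-1,3,2-dioxasilin-4-yl}-4-[(tert-butyldimethylsilyl)oxy]-2-methylhex-2-enal
Conditions: MnO2 (activated, excess), CH2Cl2, rt
Reagents that add atoms: none
Why: Manganese dioxide oxidises only the allylic alcohol, under neutral conditions that keep the sulfide and the acid-sensitive silyloxydiene intact and the enal E.

Step 12
Reactants: 17 the trienal of step 11
Product: 18 trans-decal-6-ene-9β-carbaldehyde with 1β-OTBS, 5α-CH2OBn, 8β-CH2SPh, 9α-CH3, 10β-H and the C6 enol oxygen bridged to 4β-O by Si(t-Bu)2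
Conditions: Me2AlCl (1.5 equiv), CH2Cl2, −78 → −20 °C
Reagents that add atoms: none
Why: Proposed new method: the Me2AlCl-bound enal and the electron-rich silyloxydiene should combine in a concerted, asynchronous normal-demand [4+2] cycloaddition in which the nucleophilic diene terminus C5 (beside the silyloxy carbon C6) bonds to the enal β-carbon C10 and C8 bonds to C9, so polarity and tether agree; the closest known reaction type is the type 1 intramolecular Diels–Alder reaction of 1,7,9-decatrienals with an acyclic 2-silyloxydiene and a terminally activated E-dienophile, and what is new is the diene held in a 4H-1,3,2-dioxasiline ring and the formation of two quaternary carbons (C5, C9) in one event. Ring B (C5–C10) closes as the six-membered cycloaddition ring and ring A (C1–C5, C10) as a six-membered carbocycle through the four-carbon tether C1–C4 in a chair-like fold with the tether exo and the formyl group endo, the mode that leads to the trans fusion. C5 is set by the ring-locked enol ether (C4 must be cis to the enol oxygen, so the tether is the outside and C19 the inside substituent and C19 ends cis to the exo methyl C20, syn-diaxial) and by the C4 stereocentre, which holds C3 on one face of the diene and thereby picks the face the dienophile reaches; C9 and C10 are set by the E-geometry and by the dienophile face, which the C1 stereocentre fixes through allylic 1,3-strain with the C20 methyl (H-1 near the alkene plane, the silyloxy group turned away from the diene and equatorial in the new ring). C8 comes out 8β (the outside CH2SPh group ends cis to the endo formyl group), which is accepted because C8 is erased in step 15. The step needs the endo-formyl, trans-fused mode on one matched pair of faces: the Lewis acid reinforces the endo preference of the complexed formyl group and lets the reaction run cold, out of reach of a 1,5-hydrogen shift of the Z-substituted diene, while the C1 and C4 centres both ask for the same chair tether.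

Step 13
Reactants: 18 the cycloadduct aldehyde
Product: 19 the 9β-vinyl analogue of 18 (C11=C12 in place of the formyl group)
Conditions: Ph3PCH3Br, KN(SiMe3)2, THF, 0 °C → rt
Reagents that add atoms: methyltriphenylphosphonium bromide, C[P+](c1ccccc1)(c1ccccc1)c1ccccc1.[Br-]
Why: Wittig methylenation of the non-enolisable neopentyl aldehyde; the base-stable silylene enol ether keeps C6 masked, so only C11 can react.

Step 14
Reactants: 19 the 9β-vinyl silylene enol ether
Product: 20 the sulfoxide of 19 (8β-CH2S(O)Ph, both sulfur epimers)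
Conditions: NaIO4 (1.1 equiv), MeOH/THF/H2O, 0 °C → rt
Reagents that add atoms: sodium periodate, [Na+].[O-]I(=O)(=O)=O
Why: Periodate oxidises the sulfide to the sulfoxide and stops there, and unlike a peracid it does not attack the silyl enol ether or the vinyl group.

Step 15
Reactants: 20 the sulfoxide
Product: 21 the 8(17)-methylene silyloxydiene (C8=CH2; C6=C7 enol ether still bridged to 4β-O; 9β-vinyl)
Conditions: toluene, NaHCO3 (solid), 110 °C
Reagents that add atoms: none
Why: Thermal syn-elimination of the sulfoxide can only take H-8, the single β-hydrogen, so the exocyclic alkene forms and the wrongly set C8 centre is erased; the transoid diene produced cannot react further.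

Step 16
Reactants: 21 the 8(17)-methylene silyloxydiene
Product: 22 4β-hydroxy-8-methyl-7-en-6-one (trans-decalin with 1β-OTBS, 5α-CH2OBn, 9β-vinyl, 9α-CH3)
Conditions: HF·pyridine, pyridine, THF, 0 °C → rt
Reagents that add atoms: none
Why: Buffered HF·pyridine cleaves both Si–O bonds of the cyclic di-tert-butylsilylene faster than the hindered secondary TBS ether, and the released dienol should settle as the conjugated 8-methyl-7-en-6-one, the thermodynamic tautomer (any 8(17)-ene isomer converges in step 17).

Step 17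
Reactants: 22 the hydroxy enone
Product: 23 8-methyl-7-ene-4,6-dione (1β-OTBS, 5α-CH2OBn, 9β-vinyl)
Conditions: Dess–Martin periodinane, NaHCO3, CH2Cl2, rt; then DBU (0.1 equiv)
Reagents that add atoms: none
Why: Dess–Martin oxidation of the axial 4-alcohol avoids the base-induced retro-aldol opening of ring A that threatens the hydroxy ketone, and the catalytic DBU added once the non-enolisable 1,3-dione exists only brings any deconjugated enone into conjugation.

Step 18
Reactants: 23 the enedione
Product: 24 4-methylene-8-methyl-7-en-6-one (C4=C18H2; 1β-OTBS, 5α-CH2OBn, 9β-vinyl)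
Conditions: Ph3PCH3Br, KN(SiMe3)2 (1.3 equiv of ylide), THF, −78 → 0 °C
Reagents that add atoms: methyltriphenylphosphonium bromide, C[P+](c1ccccc1)(c1ccccc1)c1ccccc1.[Br-]
Why: Wittig methylenation should take the saturated C4 ketone in preference to the conjugated, doubly flanked C6 carbonyl, the same chemoselectivity as in the olefination of the saturated carbonyl of Wieland–Miescher-type enediones.

Step 19
Reactants: 24 the methylene enone
Product: 25 19-hydroxy-4-methylene-8α-methyl-6-ketone (saturated ring B; 1β-OTBS, 9β-vinyl)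
Conditions: Li, NH3(l)/THF, t-BuOH (2 equiv), −78 °C; then isoprene, NH4Cl
Reagents that add atoms: none
Why: Dissolving-metal reduction of the enone protonates the β-carbon C8 axially from the β face, which leaves the 8α-methyl equatorial; the enolate protects C6 until the quench, the isolated alkenes survive and the benzyl ether is cleaved in the same operation.

Step 20
Reactants: 25 the hydroxy ketone
Product: 26 4-methylene-6α,19-diol (8α-CH3, 1β-OTBS, 9β-vinyl)
Conditions: NaBH4, MeOH, 0 °C
Reagents that add atoms: none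
Why: Hydride reduction with axial attack from the open β face (the α face is shielded by the axial C19 and C20 groups) should give the equatorial 6α-alcohol.

Step 21
Reactants: 26 the methylene diol
Product: 27 4α,18-epoxy-6α,19-diol (1β-OTBS, 9β-vinyl)
Conditions: VO(acac)2 (5 mol %), t-BuOOH (1.5 equiv), CH2Cl2, 0 °C → rt
Reagents that add atoms: tert-butyl hydroperoxide, CC(C)(C)OO
Why: Hydroxyl-directed vanadium-catalysed epoxidation, in which the axial α-face 19-OH (homoallylic to C4=C18, seconded by the 6α-OH) delivers oxygen to the α face and so sets C4, while the undirected vinyl group is left alone.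

Step 22
Reactants: 27 the epoxy diol
Product: 28 4α,18-epoxide 6α,19-diacetate with 1β-OTBS and 9β-vinyl
Conditions: Ac2O, pyridine, DMAP (cat.), CH2Cl2, rt
Reagents that add atoms: acetic anhydride, CC(=O)OC(C)=O
Why: DMAP-catalysed acetylation of the primary 19-OH and the secondary 6-OH installs both acetates of the target and leaves the epoxide untouched.

Step 23
Reactants: 28 the epoxy diacetate
Product: 29 the 12-alcohol (9β-CH2CH2OH; otherwise as 28)
Conditions: 9-BBN (2 equiv), THF, 0 → 40 °C; then NaBO3·4H2O, THF/H2O, rt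
Reagents that add atoms: sodium perborate, [Na+].[O-]OB=O
Why: Anti-Markovnikov hydroboration of the neopentyl vinyl group with the bulky borane, followed by perborate oxidation, which is mild enough for the acetates and the epoxide.

Step 24
Reactants: 29 the 12-alcohol
Product: 30 the 12-aldehyde (9β-CH2CHO; otherwise as 28)
Conditions: Dess–Martin periodinane, NaHCO3, CH2Cl2, rt
Reagents that add atoms: none
Why: Dess–Martin oxidation of the primary alcohol under buffered conditions; no epimerisable centre is adjacent.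

Step 25
Reactants: 30 the 12-aldehyde; 31 4-bromofuran-2(5H)-one
Product: 32 (12S)-6α,19-diacetoxy-1β-[(tert-butyldimethylsilyl)oxy]-4α,18-epoxy-12-hydroxyclerod-13-en-15,16-olide
Conditions: 31 (2 equiv), CrCl2 (4 equiv), NiCl2 (2 mol %), N-[2-(4-isopropyl-4,5-dihydrooxazol-2-yl)-6-methylphenyl]methanesulfonamide (antipode for Re-face addition), 1,8-bis(dimethylamino)naphthalene, THF, rt
Reagents that add atoms: none
Why: Nozaki–Hiyama–Kishi reaction, in which zerovalent nickel inserts into the electron-poor alkenyl bromide and transmetallation gives an alkenyl species of trivalent chromium that adds only to the aldehyde (acetates, epoxide and lactone are inert), the chromium-bound chiral ligand choosing the Re face to set 12S.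

Step 26
Reactants: 32 the 12-hydroxy butenolide
Product: 33 (12S)-6α,19-diacetoxy-1β-[(tert-butyldimethylsilyl)oxy]-18-chloro-4α,12-dihydroxyclerod-13-en-15,16-olide
Conditions: LiCl (5 equiv), AcOH (5 equiv), THF, rt
Reagents that add atoms: lithium chloride, [Li+].[Cl-]
Why: Acid-assisted SN2 opening of the spiro-epoxide by chloride at the primary carbon C18 (the tertiary, neopentyl C4 is out of reach) keeps the C4–O bond and so gives the 4α-hydroxy-18-chloride.

Step 27
Reactants: 33 the chlorohydrin silyl ether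
Product: 34 (12S)-6α,19-diacetoxy-18-chloro-1β,4α,12-trihydroxyclerod-13-en-15,16-olide
Conditions: HF·pyridine, THF, 0 °C → rt
Reagents that add atoms: none
Why: Fluoride-mediated cleavage of the secondary TBS ether, placed after the epoxide has gone so that HF cannot open it; acetates, chlorohydrin and butenolide tolerate the reagent.

Step 28
Reactants: 34 the triol; 35 (S)-2-methylbutanoic acid
Product: 36 ajugaciliatin A
Conditions: 35 (3 equiv), EDC·HCl (3 equiv), DMAP (1 equiv), CH2Cl2, 0 °C → rt
Reagents that add atoms: none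
Why: Steglich esterification should acylate both secondary alcohols (1-OH, 12-OH) while the tertiary 4-OH is too hindered to react, and the α-centre of the acid is carried over unchanged.

Compound list
1 | (R)-5-(hydroxymethyl)dihydrofuran-2(3H)-one | OC[C@H]1CCC(=O)O1 | starting material
2 | ethyl 2-(triphenylphosphoranylidene)propanoate | CCOC(=O)C(C)=P(c1ccccc1)(c1ccccc1)c1ccccc1 | starting material
3 | (R)-5-oxotetrahydrofuran-2-carbaldehyde | O=C[C@H]1CCC(=O)O1 | intermediate
4 | ethyl (E)-2-methyl-3-[(2R)-5-oxotetrahydrofuran-2-yl]prop-2-enoate | CCOC(=O)/C(C)=C/[C@H]1CCC(=O)O1 | intermediate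
5 | ethyl (2E,4R)-4-hydroxy-7-[methoxy(methyl)amino]-2-methyl-7-oxohept-2-enoate | CCOC(=O)/C(C)=C/[C@H](O)CCC(=O)N(C)OC | intermediate
6 | ethyl (2E,4R)-4-[(tert-butyldimethylsilyl)oxy]-7-[methoxy(methyl)amino]-2-methyl-7-oxohept-2-enoate | CCOC(=O)/C(C)=C/[C@H](O[Si](C)(C)C(C)(C)C)CCC(=O)N(C)OC | intermediate
7 | ethyl (2E,4R)-4-[(tert-butyldimethylsilyl)oxy]-2-methyl-7-oxohept-2-enoate | CCOC(=O)/C(C)=C/[C@H](O[Si](C)(C)C(C)(C)C)CCC=O | intermediate
8 | 3-(benzyloxy)propanal | O=CCCOCc1ccccc1 | starting material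
9 | (±)-5-(benzyloxy)pent-1-en-3-ol | C=CC(O)CCOCc1ccccc1 | intermediate
10 | 5-(benzyloxy)pent-1-en-3-one | C=CC(=O)CCOCc1ccccc1 | intermediate
11 | allyl phenyl sulfide | C=CCSc1ccccc1 | starting material
12 | (E)-1-(benzyloxy)-6-(phenylthio)hex-4-en-3-one | O=C(CCOCc1ccccc1)/C=C/CSc1ccccc1 | intermediate
13 | ethyl (2E,4R,7S,8R,10E)-8-[(benzyloxy)methyl]-4-[(tert-butyldimethylsilyl)oxy]-7-hydroxy-2-methyl-9-oxo-12-(phenylthio)dodeca-2,10-dienoate | CCOC(=O)/C(C)=C/[C@H](O[Si](C)(C)C(C)(C)C)CC[C@H](O)[C@@H](COCc1ccccc1)C(=O)/C=C/CSc1ccccc1 | intermediate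
14 | 7-O-[di-tert-butyl(trifluoromethanesulfonyloxy)silyl] ether of 13 | CCOC(=O)/C(C)=C/[C@H](O[Si](C)(C)C(C)(C)C)CC[C@H](O[Si](OS(=O)(=O)C(F)(F)F)(C(C)(C)C)C(C)(C)C)[C@@H](COCc1ccccc1)C(=O)/C=C/CSc1ccccc1 | intermediate
15 | ethyl (2E,4R)-6-{(4S)-5-[(benzyloxy)methyl]-2,2-di-tert-butyl-6-[(E)-3-(phenylthio)prop-1-en-1-yl]-4H-1,3,2-dioxasilin-4-yl}-4-[(tert-butyldimethylsilyl)oxy]-2-methylhex-2-enoate | CCOC(=O)/C(C)=C/[C@H](O[Si](C)(C)C(C)(C)C)CC[C@@H]1O[Si](C(C)(C)C)(C(C)(C)C)OC(/C=C/CSc2ccccc2)=C1COCc1ccccc1 | intermediate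
16 | corresponding (2E,4R)-hex-2-en-1-ol (CH2OH in place of CO2Et of 15) | OC/C(C)=C/[C@H](O[Si](C)(C)C(C)(C)C)CC[C@@H]1O[Si](C(C)(C)C)(C(C)(C)C)OC(/C=C/CSc2ccccc2)=C1COCc1ccccc1 | intermediate
17 | corresponding (2E,4R)-hex-2-enal (CHO in place of CO2Et of 15) | O=C/C(C)=C/[C@H](O[Si](C)(C)C(C)(C)C)CC[C@@H]1O[Si](C(C)(C)C)(C(C)(C)C)OC(/C=C/CSc2ccccc2)=C1COCc1ccccc1 | intermediate
18 | cycloadduct: trans-decal-6-ene-9β-carbaldehyde, 1β-OTBS, 5α-CH2OBn, 8β-CH2SPh, 9α-CH3, 10β-H, 4β-O–Si(t-Bu)2–O–C6 bridge | O=C[C@@]1(C)[C@@H](CSc4ccccc4)C=C3[C@]2(COCc5ccccc5)[C@@H]1[C@H](O[Si](C)(C)C(C)(C)C)CC[C@@H]2O[Si](C(C)(C)C)(C(C)(C)C)O3 | intermediate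
19 | 9β-vinyl analogue of 18 | C=C[C@@]1(C)[C@@H](CSc4ccccc4)C=C3[C@]2(COCc5ccccc5)[C@@H]1[C@H](O[Si](C)(C)C(C)(C)C)CC[C@@H]2O[Si](C(C)(C)C)(C(C)(C)C)O3 | intermediate
20 | sulfoxide of 19 (both sulfur epimers) | C=C[C@@]1(C)[C@@H](CS(=O)c4ccccc4)C=C3[C@]2(COCc5ccccc5)[C@@H]1[C@H](O[Si](C)(C)C(C)(C)C)CC[C@@H]2O[Si](C(C)(C)C)(C(C)(C)C)O3 | intermediate
21 | 8(17)-methylene silyloxydiene, silylene bridge intact, 9β-vinyl | C=C[C@@]1(C)C(=C)C=C3[C@]2(COCc4ccccc4)[C@@H]1[C@H](O[Si](C)(C)C(C)(C)C)CC[C@@H]2O[Si](C(C)(C)C)(C(C)(C)C)O3 | intermediate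
22 | 4β-hydroxy-8-methyl-7-en-6-one, 1β-OTBS, 5α-CH2OBn, 9β-vinyl | C=C[C@@]1(C)C(C)=CC(=O)[C@]2(COCc3ccccc3)[C@@H]1[C@H](O[Si](C)(C)C(C)(C)C)CC[C@@H]2O | intermediate
23 | 8-methyl-7-ene-4,6-dione, 1β-OTBS, 5α-CH2OBn, 9β-vinyl | C=C[C@@]1(C)C(C)=CC(=O)[C@]2(COCc3ccccc3)[C@@H]1[C@H](O[Si](C)(C)C(C)(C)C)CCC2=O | intermediate
24 | 4-methylene-8-methyl-7-en-6-one, 1β-OTBS, 5α-CH2OBn, 9β-vinyl | C=C[C@@]1(C)C(C)=CC(=O)[C@]2(COCc3ccccc3)[C@@H]1[C@H](O[Si](C)(C)C(C)(C)C)CCC2=C | intermediate
25 | 19-hydroxy-4-methylene-8α-methyl-6-ketone, 1β-OTBS, 9β-vinyl | C=C[C@@]1(C)[C@H](C)CC(=O)[C@]2(CO)[C@@H]1[C@H](O[Si](C)(C)C(C)(C)C)CCC2=C | intermediate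
26 | 4-methylene-6α,19-diol, 8α-CH3, 1β-OTBS, 9β-vinyl | C=C[C@@]1(C)[C@H](C)C[C@H](O)[C@]2(CO)[C@@H]1[C@H](O[Si](C)(C)C(C)(C)C)CCC2=C | intermediate
27 | 4α,18-epoxy-6α,19-diol, 1β-OTBS, 9β-vinyl | C=C[C@@]1(C)[C@H](C)C[C@H](O)[C@]2(CO)[C@@H]1[C@H](O[Si](C)(C)C(C)(C)C)CC[C@]23CO3 | intermediate
28 | 4α,18-epoxide 6α,19-diacetate, 1β-OTBS, 9β-vinyl | C=C[C@@]1(C)[C@H](C)C[C@H](OC(C)=O)[C@]2(COC(C)=O)[C@@H]1[C@H](O[Si](C)(C)C(C)(C)C)CC[C@]23CO3 | intermediate
29 | 12-alcohol (9β-CH2CH2OH), otherwise as 28 | OCC[C@@]1(C)[C@H](C)C[C@H](OC(C)=O)[C@]2(COC(C)=O)[C@@H]1[C@H](O[Si](C)(C)C(C)(C)C)CC[C@]23CO3 | intermediate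
30 | 12-aldehyde (9β-CH2CHO), otherwise as 28 | O=CC[C@@]1(C)[C@H](C)C[C@H](OC(C)=O)[C@]2(COC(C)=O)[C@@H]1[C@H](O[Si](C)(C)C(C)(C)C)CC[C@]23CO3 | intermediate
31 | 4-bromofuran-2(5H)-one | O=C1C=C(Br)CO1 | starting material
32 | (12S)-6α,19-diacetoxy-1β-[(tert-butyldimethylsilyl)oxy]-4α,18-epoxy-12-hydroxyclerod-13-en-15,16-olide | O[C@@H](C[C@@]1(C)[C@H](C)C[C@H](OC(C)=O)[C@]2(COC(C)=O)[C@@H]1[C@H](O[Si](C)(C)C(C)(C)C)CC[C@]23CO3)C1=CC(=O)OC1 | intermediate
33 | (12S)-6α,19-diacetoxy-1β-[(tert-butyldimethylsilyl)oxy]-18-chloro-4α,12-dihydroxyclerod-13-en-15,16-olide | O[C@@H](C[C@@]1(C)[C@H](C)C[C@H](OC(C)=O)[C@]2(COC(C)=O)[C@@H]1[C@H](O[Si](C)(C)C(C)(C)C)CC[C@]2(O)CCl)C1=CC(=O)OC1 | intermediate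
34 | (12S)-6α,19-diacetoxy-18-chloro-1β,4α,12-trihydroxyclerod-13-en-15,16-olide | O[C@@H](C[C@@]1(C)[C@H](C)C[C@H](OC(C)=O)[C@]2(COC(C)=O)[C@@H]1[C@H](O)CC[C@]2(O)CCl)C1=CC(=O)OC1 | intermediate
35 | (S)-2-methylbutanoic acid | CC[C@H](C)C(=O)O | starting material
36 | ajugaciliatin A | CC[C@H](C)C(=O)O[C@@H](C[C@@]1(C)[C@H](C)C[C@H](OC(C)=O)[C@]2(COC(C)=O)[C@@H]1[C@H](OC(=O)[C@@H](C)CC)CC[C@]2(O)CCl)C1=CC(=O)OC1 | target

Total step count: 28. Longest linear sequence: 25 steps (from 1: steps 1–4, then 8–28).

Steps most likely to fail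

Step 12 (the step put forward as a new method). The cycloaddition may be too slow at the doubly hindered termini, so that cleavage of the silyl enol ether or a 1,5-hydrogen shift of the diene takes over, or it may run through the exo-formyl mode to the cis-fused skeleton. The fallback sets out from 15 and comes back at 18, and makes the two bonds one after the other by known ionic chemistry. Ester 15 is treated with catalytic TBSOTf in CH2Cl2 (−78 → 0 °C). A silyl-triflate-mediated intramolecular double Michael addition should follow: Mukaiyama–Michael attack of C5 on C10 of the enoate, then 6-endo Michael closure of the ketene silyl acetal carbon C9 onto C8 of the silyl-activated enone. This should give the decalin ethyl ester F1. The first bond no longer has to form together with the second, and the second closure needs C6 and C9 trans-diequatorial on ring A, which selects the trans-fused product. Reduction with i-Bu2AlH then gives the neopentyl alcohol F2, and Parikh–Doering oxidation (SO3·pyridine, DMSO, i-Pr2NEt) returns 18. A C8 epimer would serve equally, since C8 is erased in step 15.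

Step 9. After the alcohol is silylated, deprotonation may occur at the γ-CH2 next to sulfur (C17) instead of at C5, giving the linear dienol silyl ether rather than the six-membered ring. The fallback sets out from 10 (with 7) and comes back at 15, and brings the sulfur-bearing carbon in only after the ring is closed. The aldol of step 8 is run with vinyl ketone 10 in place of 12 to give the hydroxy vinyl ketone F3. Silylene closure as in step 9 then gives the 6-vinyl dioxasiline F4, which has no γ-hydrogen to lose. Cross-metathesis of its only unhindered alkene with allyl phenyl sulfide 11 (second-generation Hoveyda–Grubbs catalyst, CH2Cl2, 40 °C) delivers 15.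

Step 25. Insertion and transmetallation of the bromobutenolide may be slow, the alkenylchromium species may be lost by ring opening, or the facial selectivity at C12 may be poor. The fallback sets out from 30 and comes back at 32, and brings the four carbons in as a furan.
- 3-Furyllithium (3-bromofuran, n-BuLi, THF, −78 °C) is added to 30 to give the 3-furyl carbinol F5 as a C12 mixture.
- Dess–Martin oxidation gives the 3-furyl ketone F6.
- CBS reduction ((R)-Me-CBS, BH3·SMe2), with the furan as the large group, is expected to set the (12S)-furyl carbinol F7.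
- Photo-oxygenation with singlet oxygen (O2, hν, rose bengal, i-Pr2NEt, CH2Cl2, −78 °C) followed by Kornblum–DeLaMare opening of the endoperoxide at the unhindered position gives the γ-hydroxybutenolide F8.
- NaBH4 followed by mild acid reduces the masked aldehyde and relactonises to 32.

Further compounds
F1 | step 12 | decalin ethyl ester (CO2Et in place of the 9β-formyl group of 18) | CCOC(=O)[C@@]1(C)[C@@H](CSc4ccccc4)C=C3[C@]2(COCc5ccccc5)[C@@H]1[C@H](O[Si](C)(C)C(C)(C)C)CC[C@@H]2O[Si](C(C)(C)C)(C(C)(C)C)O3
F2 | step 12 | neopentyl alcohol (9β-CH2OH analogue of 18) | OC[C@@]1(C)[C@@H](CSc4ccccc4)C=C3[C@]2(COCc5ccccc5)[C@@H]1[C@H](O[Si](C)(C)C(C)(C)C)CC[C@@H]2O[Si](C(C)(C)C)(C(C)(C)C)O3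
F3 | step 9 | ethyl (2E,4R,7S,8R)-8-[(benzyloxy)methyl]-4-[(tert-butyldimethylsilyl)oxy]-7-hydroxy-2-methyl-9-oxoundeca-2,10-dienoate | CCOC(=O)/C(C)=C/[C@H](O[Si](C)(C)C(C)(C)C)CC[C@H](O)[C@@H](COCc1ccccc1)C(=O)C=C
F4 | step 9 | ethyl (2E,4R)-6-{(4S)-5-[(benzyloxy)methyl]-2,2-di-tert-butyl-6-ethenyl-4H-1,3,2-dioxasilin-4-yl}-4-[(tert-butyldimethylsilyl)oxy]-2-methylhex-2-enoate | CCOC(=O)/C(C)=C/[C@H](O[Si](C)(C)C(C)(C)C)CC[C@@H]1O[Si](C(C)(C)C)(C(C)(C)C)OC(C=C)=C1COCc1ccccc1
F5 | step 25 | 3-furyl carbinol (C12 epimer mixture; furan-3-yl in place of the butenolide of 32) | OC(C[C@@]1(C)[C@H](C)C[C@H](OC(C)=O)[C@]2(COC(C)=O)[C@@H]1[C@H](O[Si](C)(C)C(C)(C)C)CC[C@]23CO3)c1ccoc1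
F6 | step 25 | 3-furyl ketone (C12=O) | O=C(C[C@@]1(C)[C@H](C)C[C@H](OC(C)=O)[C@]2(COC(C)=O)[C@@H]1[C@H](O[Si](C)(C)C(C)(C)C)CC[C@]23CO3)c1ccoc1
F7 | step 25 | (12S)-3-furyl carbinol | O[C@@H](C[C@@]1(C)[C@H](C)C[C@H](OC(C)=O)[C@]2(COC(C)=O)[C@@H]1[C@H](O[Si](C)(C)C(C)(C)C)CC[C@]23CO3)c1ccoc1
F8 | step 25 | γ-hydroxybutenolide (16-hydroxy-15,16-olide analogue of 32) | O[C@@H](C[C@@]1(C)[C@H](C)C[C@H](OC(C)=O)[C@]2(COC(C)=O)[C@@H]1[C@H](O[Si](C)(C)C(C)(C)C)CC[C@]23CO3)C1=CC(=O)OC1O
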